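Late in these runs the starting material is still falling: at 20.0 h alpha read 47.1 % and epsilon 43.0 %, each with a scatter of 1 percentage point.

| setting | alpha | epsilon | amber | violet |
|---|---|---|---|---|
| starting material | 0.85 M | 0.85 M | 0.85 M | 0.85 M |
| partner | 2.55 M | 2.55 M | 2.55 M | 2.55 M |
| free catalyst | 5 mM | 7.4 mM | 5.5 mM | 4.2 mM |
| added ligand | 7.9 mM | 7.9 mM | 7.9 mM | 7.9 mM |
| remark | run made earlier | run made earlier |  |  |
| time |  |  | 30 h | 30 h |

| run | time / h | target / % | starting material / % | over-reaction product / % |
|---|---|---|---|---|
| alpha | 3.00 | 29.0 | 69.4 | 1.1 |
| alpha | 6.00 | 34.3 | 58.9 | 2.4 |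
| alpha | 10.0 | 37.5 | 53.0 | 9.5 |
| alpha | 12.0 | 38.0 | 53.0 | 9.1 |
| alpha | 15.0 | 38.4 | 48.9 | 12.8 |
| alpha | 20.0 | 36.8 | 47.1 | 17.1 |
| epsilon | 3.00 | 35.0 | 62.9 | 3.2 |
| epsilon | 6.00 | 39.1 | 55.0 | 8.2 |
| epsilon | 10.0 | 37.5 | 50.4 | 12.0 |
| epsilon | 12.0 | 35.5 | 48.6 | 16.2 |
| epsilon | 15.0 | 35.2 | 47.3 | 19.2 |
| epsilon | 20.0 | 33.2 | 43.0 | 25.9 |

(each reading ± 1 percentage point)

1. which of these there is most of at the end, counted by the starting material in it, amber (starting material / target / over-reaction product)
2. which of these there is most of at the end, counted by the starting material in it, violet (starting material / target / over-reaction product)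
3. how much there is at the end of the one of these that leads, in percent of the starting material charged: amber
4. how much there is at the end of the one of these that leads, in percent of the starting material charged: violet

For the next shift: amber and violet differ from these runs in free catalyst and time, with added ligand charged alike. Epsilon was charged with more free catalyst than alpha, and the two runs differ in nothing else. At 20.0 h, epsilon's over-reaction product reads 1.51 times alpha's, and its catalyst charge is 1.48 times alpha's, so the making of over-reaction product reads as first order in that charge.

The clock is therefore catalyst-hours, charge times time: alpha ended at 100 mM·h and epsilon at 148 mM·h. The toll, the share of charged starting material lost per catalyst-hour between those last readings, reads 8.54 × 10⁻⁴ /mM/h.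

Violet will reach 126 mM·h, between the two, and amber 165 mM·h, just beyond epsilon. My reckoning therefore leaves 41.5 % starting material in amber and 44.9 % in violet. The same line for over-reaction product gives amber 29.0 %, less than its starting material, and target stood at 0.772 of starting material in epsilon.

Leave the catalyst charge alone: on this line, the 1.30 mM between amber and violet is worth 3.4 points.

The forecast names starting material as leader in both, at 41 % for amber and 44.5 % for violet, on the ground that “The runs should therefore collapse on catalyst × time”. Both values stand within 1 point of my line.

    starting material + partner + free catalyst ⇌ target + free catalyst, rate k1*[starting material]*[partner]*[free catalyst] forward; the back reaction follows from the equilibrium constant (K = 0.400 /M, k = 15.0 /M²/h)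
    free catalyst + target → spent catalyst (k = 0.00400 /M/h)
    free catalyst + target → free catalyst + over-reaction product (k = 7.30 /M/h)
    free catalyst + added ligand ⇌ idle complex (K = 76.0 /M, k = 20.0 /M/h)

Amber ends with 41.5 % starting material and violet with 45.0 %, ahead of target at 30.8 % and 34.0 %. At 30.0 h amber makes target at 0.533 of the rate it uses it up, each step taken net. Amber read at 5.0 d stands 495 mM·h further on the clock, for which the toll gives a fall of 42 points. That flask holds 16.6 % starting material, a fall of 25 points, beside 72.3 % over-reaction product.

(Readings and results come from a simulation from invented constants; the scatter is artificial.)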